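Take the feed of reagent as a share of its charge per hour, then count how long it needs to deliver one substrate charge.

| flask | substrate | reagent in the second phase | remark | time | volume of the second phase over the first |
|---|---|---|---|---|---|
| theta | 0.10 M | 0.26 M | run made earlier |  |  |
| alpha | 0.15 M | 0.26 M | run made earlier |  |  |
| gamma | 0.20 M | 0.39 M | run made earlier |  |  |
| flask | 0.20 M | 0.260 M |  | 8.0 h | 1.0 |

| run | time / h | target / % |
|---|---|---|
| theta | 0.250 | 40.7 |
| theta | 0.417 | 56.3 |
| theta | 0.667 | 64.2 |
| theta | 1.00 | 48.9 |
| theta | 2.00 | 23.0 |
| theta | 3.00 | 10.8 |
| theta | 5.00 | 2.4 |
| alpha | 0.250 | 27.9 |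
| alpha | 0.417 | 40.4 |
| alpha | 0.667 | 50.2 |
| alpha | 1.00 | 50.7 |
| alpha | 2.00 | 24.1 |
| alpha | 3.00 | 12.0 |
| alpha | 5.00 | 1.8 |
| gamma | 0.250 | 31.9 |
| gamma | 0.500 | 48.4 |
| gamma | 1.00 | 54.1 |
| gamma | 2.50 | 15.7 |
| gamma | 5.00 | 1.2 |

(readings scatter by 1 percentage point)

- charges count per volume of the first phase; a concentration in a rate is the amount of a species over the volume of its own phase; every rate counts per litre of the first phase
- the numbers in the tables scatter with a standard deviation of 1 percentage point
- the earlier runs hold the two phases in the same ratio of volumes as the flask asked about
- a reading or a percentage of target counts all its forms, free or not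

- the moment within 8.0 h at which there is most target
- the amount of target, in percent of the substrate charged, at that time

Question: what do the first readings say? Answer: at 0.250 h, theta holds 40.7% of its substrate charge, alpha 27.9% and gamma 31.9%. Reckoned against each run's reagent charge, these readings give on average a feed of 0.641 /h, as a share of that charge.

Question: what do you count with that? Answer: for the flask it gives 1.20 h, the turnover time: the hours the starting feed needs to deliver one substrate charge.

Question: and the loss? Answer: in theta, the readings of target fall from 23.0% to 10.8% between 2.00 h and 3.00 h, which reads as a first-order loss of 0.756 /h.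

Question: what is your rule for these runs, at this ratio of phase volumes? Answer: I put the peak near one turnover time, at the share that first-order loss leaves over that time. Theta has 0.600 h and 63.5%, against a highest reading of 64.2% at 0.667 h. Alpha has 0.899 h and 50.7%, against 50.7% at 1.00 h. Gamma has 0.799 h and 54.7%, against 54.1% at 1.00 h.

Question: but the flask turns over more slowly than any of these? Answer: yes, so this is extrapolation. I still commit to 1.20 h and 40.4%.

The forecast says 1.2 h (1 h to 1.5 h) and 43% (38% to 49%), on this ground: “formation looks saturated in substrate and proportional to reagent”. Its amount is higher than my 40.4%.

The flask gives 43.8% at 1.09 h.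

    substrate + reagent in the reaction phase → target (k = 12.0 /M/min)
    reagent in the reaction phase ⇌ reagent in the second phase, rate k2*([reagent in the reaction phase] - [reagent in the second phase]/K2) per volume of the first phase (partition coefficient = 0.980, kL = 0.0150 /min)
    target → decomposed product (k = 0.0260 /min)
    target ⇌ product in the second phase, rate k4*([target] - [product in the second phase]/K4) per volume of the first phase (partition coefficient = 0.780, kL = 0.0360 /min)
    2 substrate → self-condensation product (k = 0.00720 /M/min)

That peak lies inside both forecast ranges, earlier than the turnover time of 1.20 h and higher than 40.4%. The neighbouring flask, with 0.34 M of substrate, has a turnover time of 2.04 h, and that loss leaves 21.4%; its highest amount of target is 26.6%. Its reagent charge is 76.5% of its substrate charge, which makes reagent the limiting reagent there. At 8.00 h that neighbouring flask keeps 0.0845% of its reagent in the second phase, with 6.1% of its substrate left.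

(Readings and results were generated by integration with constants of no real substance; the scatter is artificial.)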